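**Retrosynthetic overview**
1. Last bond: C-2 of (4S)-4-hydroxycyclohexane-1,3-dione to C-1' of the side chain, by reductive Knoevenagel alkylation with a tetrahydrofuran-2-carbaldehyde. The six-membered ring is bought as 3-ethoxycyclohexenone and only hydroxylated.
2. Tetrahydrofuran (the only ring that is built): the C-5' hydroxyl closes onto C-2' of a 2',3'-epoxide, run in one flask as epoxidation / Payne shift / 5-exo opening, so that C-2' is inverted twice.
3. The epoxide and its two centres come from Sharpless epoxidation of (5R)-5-hydroxy-(2E,6E)-farnesol.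
4. C-5' and the C15 chain come from an asymmetric vinylogous Mukaiyama aldol of geranial with the silyl dienolate of methyl 3-methylbut-2-enoate, then ester reduction.
5. Ring order: tetrahydrofuran first (step 4); the carbocycle is joined in the last step.

Assumption 1: the biosynthesis is taken to be 2',3'-epoxidation and C-5' hydroxylation of a 2-farnesylcyclohexane-1,3-dione, then closure of the C-5' hydroxyl onto C-2' of the epoxide.
Assumption 2: geranial (pure E-citral) is bought as the single isomer; the sense of induction quoted for steps 2 and 6 is from recalled precedent and must be confirmed by Mosher analysis, the antipodal catalyst and reagent being equally available.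

**Step 1**
Reactants: 1 methyl 3-methylbut-2-enoate
Product: 3 tert-butyl[(1-methoxy-3-methylbuta-1,3-dien-1-yl)oxy]dimethylsilane, via lithium dienolate 2 (not isolated)
Conditions: LiN(iPr)2 (1.1 eq), THF, −78 °C; TBSCl (1.2 eq), DMPU, −78 °C → rt; distil
Reagents that add atoms: lithium diisopropylamide, [Li+].CC(C)[N-]C(C)C (lithium, held in 2 only); tert-butyldimethylsilyl chloride, CC(C)(C)[Si](C)(C)Cl
Why: Kinetic γ-deprotonation of the enoate and O-silylation of the dienolate (silyl ketene acetal formation) give the cross-conjugated silyl dienol ether; no stereocentre is formed.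

**Step 2**
Reactants: 3 tert-butyl[(1-methoxy-3-methylbuta-1,3-dien-1-yl)oxy]dimethylsilane; 4 geranial
Product: 6 methyl (2E,5R,6E)-5-hydroxy-3,7,11-trimethyldodeca-2,6,10-trienoate, via trichlorosilyl ether 5 (not isolated)
Conditions: SiCl4 (1.1 eq), Denmark's chiral binaphthyldiamine bisphosphoramide (2 mol %, the antipode that directs Re-face attack), iPr2NEt (10 mol %), CH2Cl2, −78 °C; then sat. aq NaHCO3
Reagents that add atoms: silicon tetrachloride, Cl[Si](Cl)(Cl)Cl (SiCl3 group, held in 5 only)
Why: Lewis-base-activated SiCl4 vinylogous Mukaiyama aldol reaction, in which the phosphoramide-bound trichlorosilyl cation binds geranial and the dienol ether attacks through its unhindered γ-carbon on the Re face in an open transition state, setting C-5 as R and giving the 2E olefin from the s-trans diene.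

**Step 3**
Reactants: 6 methyl (2E,5R,6E)-5-hydroxy-3,7,11-trimethyldodeca-2,6,10-trienoate
Product: 7 (2E,5R,6E)-3,7,11-trimethyldodeca-2,6,10-triene-1,5-diol
Conditions: iBu2AlH (3.5 eq), CH2Cl2, −78 → 0 °C; aq potassium sodium tartrate
Reagents that add atoms: none
Why: 1,2-Selective ester reduction by the aluminium hydride gives the E-allylic alcohol that will direct the epoxidation; C-5 and both olefin geometries are untouched.

**Step 4 (key step)**
Reactants: 7 (2E,5R,6E)-3,7,11-trimethyldodeca-2,6,10-triene-1,5-diol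
Product: 10 (2S,3S,5R)-5-[(1E)-2,6-dimethylhepta-1,5-dien-1-yl]-2-(hydroxymethyl)-3-methyloxolan-3-ol, via epoxy diol 8 (not isolated), via terminal epoxide 9 (not isolated)
Conditions: Ti(OiPr)4 (0.2 eq), L-(+)-diethyl tartrate (0.24 eq), t-BuOOH (1.1 eq), 4 Å MS, CH2Cl2, −25 °C; then 1 M aq NaOH, t-BuOH, 0 → 40 °C
Reagents that add atoms: tert-butyl hydroperoxide, CC(C)(C)OO (the epoxide oxygen, which ends as the 3-hydroxyl)
Why: Katsuki–Sharpless epoxidation with the L-(+)-tartrate oxidises only the primary-allylic-alcohol olefin to the (2S,3S)-epoxide (the 5R secondary allylic alcohol is the slow-reacting enantiomer for this tartrate), and in base a Payne rearrangement inverts C-2 to the terminal epoxide, which the C-5 alkoxide opens 5-exo-tet at C-2 with a second inversion, so that all three ring centres follow from stereospecific SN2 events (net retention at C-2, C-3 and C-5 untouched).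

**Step 5**
Reactants: 10 (2S,3S,5R)-5-[(1E)-2,6-dimethylhepta-1,5-dien-1-yl]-2-(hydroxymethyl)-3-methyloxolan-3-ol
Product: 11 (2R,3S,5R)-5-[(1E)-2,6-dimethylhepta-1,5-dien-1-yl]-3-hydroxy-3-methyloxolane-2-carbaldehyde
Conditions: TEMPO (0.1 eq), PhI(OAc)2 (1.1 eq), CH2Cl2, 0 °C → rt; used crude
Reagents that add atoms: none
Why: Oxoammonium (TEMPO/PhI(OAc)2) oxidation is selective for the primary alcohol over the tertiary one and inert to the trisubstituted olefins, and the near-neutral medium leaves the α-alkoxy centre unepimerised (the descriptor changes from 2S to 2R only through the priority rules).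

**Step 6**
Reactants: 12 3-ethoxycyclohex-2-en-1-one
Product: 15 (4S)-4-hydroxycyclohexane-1,3-dione, via lithium enolate 13 (not isolated), via hydroxy enol ether 14 (not isolated)
Conditions: LiN(iPr)2 (1.1 eq), THF, −78 °C; (−)-(2S,8aR)-(camphorylsulfonyl)oxaziridine (1.2 eq), −78 °C; then 1 M HCl, THF, 0 °C → rt; extract into aq NaHCO3, re-acidify
Reagents that add atoms: lithium diisopropylamide, [Li+].CC(C)[N-]C(C)C (lithium, held in 13 only); (−)-(2S,8aR)-(camphorylsulfonyl)oxaziridine, O=S1(=O)C[C@]23CC[C@H](C2(C)C)C[C@@]34ON14 (the C-4 hydroxyl oxygen); water, O (the new carbonyl oxygen)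
Why: Davis asymmetric enolate hydroxylation, in which the kinetic α'-lithium enolate of the vinylogous ester takes oxygen from the chiral N-sulfonyloxaziridine on one face (reagent control sets the S carbinol), followed by acid hydrolysis of the vinylogous ester to the free dione without touching C-4.

**Step 7**
Reactants: 11 (2R,3S,5R)-5-[(1E)-2,6-dimethylhepta-1,5-dien-1-yl]-3-hydroxy-3-methyloxolane-2-carbaldehyde; 15 (4S)-4-hydroxycyclohexane-1,3-dione
Product: 17 (4S)-2-{[(2S,3S,5R)-5-[(1E)-2,6-dimethylhepta-1,5-dien-1-yl]-3-hydroxy-3-methyloxolan-2-yl]methyl}-3,4-dihydroxycyclohex-2-en-1-one (CNP0194047.1), via alkylidene dione 16 (not isolated)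
Conditions: L-proline (0.2 eq), Hantzsch ester (diethyl 2,6-dimethyl-1,4-dihydropyridine-3,5-dicarboxylate, 1.1 eq), CH2Cl2, 25 °C
Reagents that add atoms: none
Why: Three-component reductive alkylation (amine-catalysed Knoevenagel condensation at C-2 of the dione, then conjugate hydride transfer from the Hantzsch ester to the alkylidene dione) forms the C-1'–C-2 bond C-selectively under neutral conditions; no new stereocentre arises and the four existing ones are not touched.

**Compound list**
1 | methyl 3-methylbut-2-enoate | COC(=O)C=C(C)C | starting material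
2 | lithium 1-methoxy-3-methylbuta-1,3-dien-1-olate (enolate geometry not defined) | [Li+].[O-]C(OC)=CC(C)=C | intermediate
3 | tert-butyl[(1-methoxy-3-methylbuta-1,3-dien-1-yl)oxy]dimethylsilane (ketene-acetal geometry not defined, used as formed) | C=C(C)C=C(OC)O[Si](C)(C)C(C)(C)C | intermediate
4 | geranial, (2E)-3,7-dimethylocta-2,6-dienal | CC(C)=CCC/C(C)=C/C=O | starting material
5 | methyl (2E,5R,6E)-3,7,11-trimethyl-5-[(trichlorosilyl)oxy]dodeca-2,6,10-trienoate | COC(=O)/C=C(\C)C[C@@H](O[Si](Cl)(Cl)Cl)/C=C(\C)CCC=C(C)C | intermediate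
6 | methyl (2E,5R,6E)-5-hydroxy-3,7,11-trimethyldodeca-2,6,10-trienoate | COC(=O)/C=C(\C)C[C@@H](O)/C=C(\C)CCC=C(C)C | intermediate
7 | (2E,5R,6E)-3,7,11-trimethyldodeca-2,6,10-triene-1,5-diol | OC/C=C(\C)C[C@@H](O)/C=C(\C)CCC=C(C)C | intermediate
8 | [(2S,3S)-3-[(2R,3E)-2-hydroxy-4,8-dimethylnona-3,7-dien-1-yl]-3-methyloxiran-2-yl]methanol | OC[C@@H]1O[C@@]1(C)C[C@@H](O)/C=C(\C)CCC=C(C)C | intermediate
9 | (2S,4R,5E)-6,10-dimethyl-2-[(2R)-oxiran-2-yl]undeca-5,9-diene-2,4-diol | C1O[C@H]1[C@@](C)(O)C[C@@H](O)/C=C(\C)CCC=C(C)C | intermediate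
10 | (2S,3S,5R)-5-[(1E)-2,6-dimethylhepta-1,5-dien-1-yl]-2-(hydroxymethyl)-3-methyloxolan-3-ol | CC(C)=CCC/C(C)=C/[C@H]1C[C@](C)(O)[C@H](CO)O1 | intermediate
11 | (2R,3S,5R)-5-[(1E)-2,6-dimethylhepta-1,5-dien-1-yl]-3-hydroxy-3-methyloxolane-2-carbaldehyde | CC(C)=CCC/C(C)=C/[C@H]1C[C@](C)(O)[C@H](C=O)O1 | intermediate
12 | 3-ethoxycyclohex-2-en-1-one | CCOC1=CC(=O)CCC1 | starting material
13 | lithium 5-ethoxycyclohexa-1,5-dien-1-olate (kinetic enolate of 12) | [Li+].[O-]C1=CCCC(OCC)=C1 | intermediate
14 | (6S)-3-ethoxy-6-hydroxycyclohex-2-en-1-one | CCOC1=CC(=O)[C@@H](O)CC1 | intermediate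
15 | (4S)-4-hydroxycyclohexane-1,3-dione (drawn as the diketone; largely enolised) | O=C1CC[C@H](O)C(=O)C1 | intermediate
16 | (4S)-2-{[(2S,3S,5R)-5-[(1E)-2,6-dimethylhepta-1,5-dien-1-yl]-3-hydroxy-3-methyloxolan-2-yl]methylidene}-4-hydroxycyclohexane-1,3-dione (exocyclic olefin geometry not defined) | CC(C)=CCC/C(C)=C/[C@H]1C[C@](C)(O)[C@H](C=C2C(=O)[C@@H](O)CCC2=O)O1 | intermediate
17 | (4S)-2-{[(2S,3S,5R)-5-[(1E)-2,6-dimethylhepta-1,5-dien-1-yl]-3-hydroxy-3-methyloxolan-2-yl]methyl}-3,4-dihydroxycyclohex-2-en-1-one | CC(C)=CCC/C(C)=C/[C@H]1C[C@](C)(O)[C@H](CC2=C(O)[C@@H](O)CCC2=O)O1 | target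

**Totals**
Total steps: 7. Longest linear sequence: 6 steps (1 → 2 → 3 → 4 → 5 → 7); step 6 is a one-step side branch.

**Steps most likely to fail, with fallbacks**

Step 4. The C-5 alkoxide could open the Payne epoxide 9 at C-1 (6-endo, giving a tetrahydropyran), or hydroxide could open it first. The fallback replaces the double-inversion cascade by a direct single-inversion closure on a cis-epoxide. It sets out from 3 and 4 and comes back to the route at 10. 3 and 4 are joined under Cu(OTf)2 / Tol-BINAP / Bu4N[Ph3SiF2] catalysis (asymmetric vinylogous aldol with lactonisation in the flask, ligand antipode chosen for 6R) to the lactone (6R)-6-[(1E)-2,6-dimethylhepta-1,5-dien-1-yl]-4-methyl-5,6-dihydro-2H-pyran-2-one F1, whose ring fixes the 2Z geometry. Alkaline H2O2 (NaOH, MeOH, 0 °C) is expected to epoxidise the enoate anti to the C-6 side chain, giving (1S,4R,6S)-4-[(1E)-2,6-dimethylhepta-1,5-dien-1-yl]-6-methyl-3,7-dioxabicyclo[4.1.0]heptan-2-one F2. LiBH4 (THF, 0 °C) reduces the lactone to the cis-epoxy diol [(2R,3S)-3-[(2R,3E)-2-hydroxy-4,8-dimethylnona-3,7-dien-1-yl]-3-methyloxiran-2-yl]methanol F3. Camphorsulfonic acid (CH2Cl2, 0 °C) then lets the C-5 hydroxyl open the epoxide directly at C-2 (5-endo, one inversion), which gives 10.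

Step 6. The level of induction of the oxaziridine on this trisubstituted cyclic enolate is uncertain (the antipode is used if the sense is opposite), and the α-ketol 15 may isomerise in acid. The fallback replaces reagent control by enzymatic resolution. It sets out from 12 and comes back to the route at 14. Mn(OAc)3 (benzene, reflux) α'-acetoxylates 12 to racemic 4-ethoxy-2-oxocyclohex-3-en-1-yl acetate F4. An enantioselective lipase- or esterase-mediated hydrolysis (pH 7 buffer) is chosen so that the (S)-alcohol 14 is released and separated from the unreacted (R)-acetate; if the enzyme leaves the S enantiomer as the acetate instead, it is methanolysed with K2CO3/MeOH. 14, now isolated, is hydrolysed with 1 M HCl as in step 6 to give 15.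

Step 7. The hydroxy dione 15 may not survive the amine catalyst, and the β-hydroxy aldehyde 11 may epimerise or eliminate before condensation. The fallback moves the ring hydroxylation to the end. It sets out from 11 and comes back to the route at 17. 11 is alkylated under the same proline / Hantzsch ester conditions with commercial cyclohexane-1,3-dione to give 2-{[(2S,3S,5R)-5-[(1E)-2,6-dimethylhepta-1,5-dien-1-yl]-3-hydroxy-3-methyloxolan-2-yl]methyl}-3-hydroxycyclohex-2-en-1-one F5. Its trianion (LiN(iPr)2, 3.3 eq, THF/DMPU, −78 °C) is hydroxylated at the γ-carbon (C-4) with the same chiral oxaziridine to give 17.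

**Further compounds**
F1 | step 4 | (6R)-6-[(1E)-2,6-dimethylhepta-1,5-dien-1-yl]-4-methyl-5,6-dihydro-2H-pyran-2-one | CC(C)=CCC/C(C)=C/[C@H]1CC(C)=CC(=O)O1
F2 | step 4 | (1S,4R,6S)-4-[(1E)-2,6-dimethylhepta-1,5-dien-1-yl]-6-methyl-3,7-dioxabicyclo[4.1.0]heptan-2-one | CC(C)=CCC/C(C)=C/[C@H]1C[C@]2(C)O[C@@H]2C(=O)O1
F3 | step 4 | [(2R,3S)-3-[(2R,3E)-2-hydroxy-4,8-dimethylnona-3,7-dien-1-yl]-3-methyloxiran-2-yl]methanol | OC[C@H]1O[C@@]1(C)C[C@@H](O)/C=C(\C)CCC=C(C)C
F4 | step 6 | racemic 4-ethoxy-2-oxocyclohex-3-en-1-yl acetate | CCOC1=CC(=O)C(OC(C)=O)CC1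
F5 | step 7 | 2-{[(2S,3S,5R)-5-[(1E)-2,6-dimethylhepta-1,5-dien-1-yl]-3-hydroxy-3-methyloxolan-2-yl]methyl}-3-hydroxycyclohex-2-en-1-one | CC(C)=CCC/C(C)=C/[C@H]1C[C@](C)(O)[C@H](CC2=C(O)CCCC2=O)O1
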